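**Plan**

- Retrosynthesis: the C2=C3 double bond is traced back to an isoflavanone, the O1–C2 bond is opened by retro-oxa-Michael to a 2-aryl-1-(2,4,6-trioxygenated phenyl)propenone, and the C4a–C4 and C4–C3 bonds on either side of the ketone are cut together. This leaves a ring A iodide, carbon monoxide and a 1-arylvinylboronate carrying ring B.
- Enabling feature: C4 is a lone ketone carbon between C4a, which sits between the two equivalent oxygens (at C5 and C8a) of a symmetrical phloroglucinol ring A, and C3, which bears ring B. C4 can therefore enter as CO without any regiochemical question.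
- Forward order: ring A iodide (steps 1–2) and ring B boronate (steps 3–5) are joined through CO (step 6). Ring C then closes by 6-endo oxa-Michael addition (step 7) and is dehydrogenated to the 4-pyranone (step 8).
- Stereochemistry: the target is achiral. The only stereocentre on the way (C3 of the isoflavanone) forms racemic and is erased in step 8.

Key step: step 6

Remark: the final dehydrogenation is run through the silyl enol ether with Pd(OAc)2 rather than with a quinone oxidant at high temperature, because the benzylic-allylic CH2 of the prenyl group on the electron-rich ring B is a likely site of hydride abstraction.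

**Route**

Step 1
Reactants: 1 phloroglucinol (anhydrous)
Product: 2 1,3,5-tris(methoxymethoxy)benzene
Conditions: NaH, MOMCl, DMF, 0 °C to rt
Reagents that add atoms: chloromethyl methyl ether, COCCl
Why: Threefold Williamson-type O-alkylation of the phloroglucinol trianion with the hard electrophile MOMCl should favour ether formation over C-alkylation and give the symmetrical tris(acetal), in which all three ring positions are equivalent.

Step 2
Reactants: 2 1,3,5-tris(methoxymethoxy)benzene
Product: 3 2-iodo-1,3,5-tris(methoxymethoxy)benzene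
Conditions: n-BuLi, THF, 0 °C; then I2, −78 °C to rt
Reagents that add atoms: iodine, II
Why: Directed ortho-metalation: every ring hydrogen lies between two coordinating OMOM groups and the three are equivalent, so n-BuLi should give a single aryllithium, which iodine converts into the iodide.

Step 3
Reactants: 4 3-bromo-4,5-dimethoxybenzaldehyde; 5 tributyl(3-methylbut-2-en-1-yl)stannane
Product: 6 3,4-dimethoxy-5-(3-methylbut-2-en-1-yl)benzaldehyde
Conditions: Pd(PPh3)4 (5 mol%), DMF, 100 °C
Reagents that add atoms: none
Why: Stille coupling: zerovalent palladium inserts into the carbon–bromine bond of the aldehyde-activated arene and the allylic stannane transfers through its tin-bearing carbon, which should deliver the linear prenyl group while the aldehyde stays inert in the neutral medium.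

Step 4
Reactants: 6 3,4-dimethoxy-5-(3-methylbut-2-en-1-yl)benzaldehyde
Product: 7 5-ethynyl-1,2-dimethoxy-3-(3-methylbut-2-en-1-yl)benzene
Conditions: dimethyl (1-diazo-2-oxopropyl)phosphonate, K2CO3, MeOH, 0 °C to rt
Reagents that add atoms: dimethyl (1-diazo-2-oxopropyl)phosphonate, CC(=O)C(=[N+]=[N-])P(=O)(OC)OC
Why: Ohira–Bestmann variant of the Seyferth–Gilbert homologation: methanolysis of the reagent frees the diazomethylphosphonate anion, which olefinates the non-enolisable aldehyde and loses nitrogen with a 1,2-hydride shift to the terminal alkyne under conditions that leave the prenyl group alone.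

Step 5
Reactants: 7 5-ethynyl-1,2-dimethoxy-3-(3-methylbut-2-en-1-yl)benzene; 8 bis(pinacolato)diboron
Product: 9 2-{1-[3,4-dimethoxy-5-(3-methylbut-2-en-1-yl)phenyl]ethenyl}-4,4,5,5-tetramethyl-1,3,2-dioxaborolane
Conditions: CuCl(SIMes) (5 mol%; SIMes = 1,3-dimesitylimidazolidin-2-ylidene), NaOtBu (cat.), MeOH (2 equiv), THF, −50 °C to rt
Reagents that add atoms: none
Why: NHC–copper-catalysed protoboration (formal Markovnikov hydroboration): the N-aryl carbene–copper boryl adds syn across the terminal alkyne with boron at the aryl-bearing carbon and methanol protonates the alkenylcopper, while the trisubstituted prenyl olefin is too hindered to insert.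

Step 6
Reactants: 3 2-iodo-1,3,5-tris(methoxymethoxy)benzene; 9 2-{1-[3,4-dimethoxy-5-(3-methylbut-2-en-1-yl)phenyl]ethenyl}-4,4,5,5-tetramethyl-1,3,2-dioxaborolane; 10 carbon monoxide
Product: 11 2-[3,4-dimethoxy-5-(3-methylbut-2-en-1-yl)phenyl]-1-[2,4,6-tris(methoxymethoxy)phenyl]prop-2-en-1-one
Conditions: PdCl2(IPr)(3-chloropyridine) (5 mol%; IPr = 1,3-bis(2,6-diisopropylphenyl)imidazol-2-ylidene), Cs2CO3, CO (5 bar), PhCl–H2O (20:1), 80 °C
Reagents that add atoms: none
Why: Zerovalent palladium released from the carbene precatalyst inserts into the carbon–iodine bond of 3; the resulting arylpalladium iodide is crowded and electron-rich because of its two ortho OMOM groups, so migratory insertion of CO to the aroylpalladium is fast and relieves strain, whereas direct transmetalation at the hindered aryl centre is slow. The carbonate-activated boronate 9 then hands its 1-arylvinyl group to the aroylpalladium, and reductive elimination forms the C4–C3 bond, giving the cross-conjugated enone and returning zerovalent palladium. The closest known reaction type is the carbonylative Suzuki–Miyaura coupling of ortho-disubstituted aryl iodides under NHC–palladium catalysis, and of aryl iodides with alkenylboron reagents to aryl vinyl ketones. No ring is closed and no stereocentre is created. The selectivity required is carbonylative over direct coupling; it is secured by the two ortho substituents of 3, by CO pressure and by the bulky ligand, and the symmetry of 3 removes any regiochemical issue. The MOM acetals, the prenyl olefin and the methyl ethers should be inert to the weakly basic, non-nucleophilic medium.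

Step 7
Reactants: 11 2-[3,4-dimethoxy-5-(3-methylbut-2-en-1-yl)phenyl]-1-[2,4,6-tris(methoxymethoxy)phenyl]prop-2-en-1-one
Product: 13 racemic 5,7-dihydroxy-3-[3,4-dimethoxy-5-(3-methylbut-2-en-1-yl)phenyl]chroman-4-one, via trihydroxy enone 12 (not isolated)
Conditions: conc. HCl (cat.), MeOH, 50 °C; then NaOAc (cat.), rt, under argon
Reagents that add atoms: none
Why: Acid-catalysed acetal exchange with methanol strips the three MOM groups, and either of the two equivalent ortho hydroxyls then adds to the unhindered methylene terminus of the enone by 6-endo-trig oxa-Michael addition, completed under acetate buffering; the prenyl group has no free ortho hydroxyl, so no chroman can form, and the C3 stereocentre arises racemic because it is erased in the next step.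

Step 8
Reactants: 13 racemic 5,7-dihydroxy-3-[3,4-dimethoxy-5-(3-methylbut-2-en-1-yl)phenyl]chroman-4-one
Product: 16 piscerythrinetin (5,7-dihydroxy-3-[3,4-dimethoxy-5-(3-methylbut-2-en-1-yl)phenyl]-4H-chromen-4-one), via tris(trimethylsilyl) enol ether 14 (not isolated), via bis(trimethylsilyl) isoflavone 15 (not isolated)
Conditions: TMSOTf, Et3N, CH2Cl2, 0 °C; hexane trituration, filtration, evaporation; Pd(OAc)2 (1.1 equiv), MeCN, rt; then MeOH, HCl (cat.), rt
Reagents that add atoms: none
Why: Saegusa–Ito oxidation: soft enolisation silylates the C4 ketone towards C3 (and both phenols), Pd(OAc)2 converts the silyl enol ether into a palladium enolate that loses a C2 hydrogen by β-hydride elimination to give the chromone, and methanolysis frees the phenols; the mild conditions should leave the prenyl group and the electron-rich ring B untouched.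

**Compound list**

1 | phloroglucinol | Oc1cc(O)cc(O)c1 | starting material
2 | 1,3,5-tris(methoxymethoxy)benzene | COCOc1cc(OCOC)cc(OCOC)c1 | intermediate
3 | 2-iodo-1,3,5-tris(methoxymethoxy)benzene | COCOc1cc(OCOC)c(I)c(OCOC)c1 | intermediate
4 | 3-bromo-4,5-dimethoxybenzaldehyde | COc1cc(C=O)cc(Br)c1OC | starting material
5 | tributyl(3-methylbut-2-en-1-yl)stannane | CCCC[Sn](CCCC)(CCCC)CC=C(C)C | starting material
6 | 3,4-dimethoxy-5-(3-methylbut-2-en-1-yl)benzaldehyde | COc1cc(C=O)cc(CC=C(C)C)c1OC | intermediate
7 | 5-ethynyl-1,2-dimethoxy-3-(3-methylbut-2-en-1-yl)benzene | COc1cc(C#C)cc(CC=C(C)C)c1OC | intermediate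
8 | bis(pinacolato)diboron | CC1(C)OB(B2OC(C)(C)C(C)(C)O2)OC1(C)C | starting material
9 | 2-{1-[3,4-dimethoxy-5-(3-methylbut-2-en-1-yl)phenyl]ethenyl}-4,4,5,5-tetramethyl-1,3,2-dioxaborolane | C=C(B1OC(C)(C)C(C)(C)O1)c1cc(OC)c(OC)c(CC=C(C)C)c1 | intermediate
10 | carbon monoxide | [C-]#[O+] | starting material
11 | 2-[3,4-dimethoxy-5-(3-methylbut-2-en-1-yl)phenyl]-1-[2,4,6-tris(methoxymethoxy)phenyl]prop-2-en-1-one | C=C(C(=O)c1c(OCOC)cc(OCOC)cc1OCOC)c1cc(OC)c(OC)c(CC=C(C)C)c1 | intermediate
12 | 2-[3,4-dimethoxy-5-(3-methylbut-2-en-1-yl)phenyl]-1-(2,4,6-trihydroxyphenyl)prop-2-en-1-one | C=C(C(=O)c1c(O)cc(O)cc1O)c1cc(OC)c(OC)c(CC=C(C)C)c1 | intermediate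
13 | racemic 5,7-dihydroxy-3-[3,4-dimethoxy-5-(3-methylbut-2-en-1-yl)phenyl]chroman-4-one | COc1cc(C2COc3cc(O)cc(O)c3C2=O)cc(CC=C(C)C)c1OC | intermediate
14 | 3-[3,4-dimethoxy-5-(3-methylbut-2-en-1-yl)phenyl]-4,5,7-tris(trimethylsilyloxy)-2H-chromene | COc1cc(C2=C(O[Si](C)(C)C)c3c(O[Si](C)(C)C)cc(O[Si](C)(C)C)cc3OC2)cc(CC=C(C)C)c1OC | intermediate
15 | 3-[3,4-dimethoxy-5-(3-methylbut-2-en-1-yl)phenyl]-5,7-bis(trimethylsilyloxy)-4H-chromen-4-one | COc1cc(-c2coc3cc(O[Si](C)(C)C)cc(O[Si](C)(C)C)c3c2=O)cc(CC=C(C)C)c1OC | intermediate
16 | piscerythrinetin, 5,7-dihydroxy-3-[3,4-dimethoxy-5-(3-methylbut-2-en-1-yl)phenyl]-4H-chromen-4-one | COc1cc(-c2coc3cc(O)cc(O)c3c2=O)cc(CC=C(C)C)c1OC | target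

**Summary**

Total step count: 8. Longest linear sequence: 6 steps (steps 3, 4, 5, 6, 7, 8 from 3-bromo-4,5-dimethoxybenzaldehyde); the ring A branch contributes 2 steps before the convergence.

Steps most likely to fail:

1. Step 6. The hindered 1,1-disubstituted alkenylboronate may transmetalate too slowly, so that the aroylpalladium is intercepted by water or carbonate, direct coupling without CO leaks through, the boronate protodeboronates, or the α-aryl enone oligomerises in the warm basic medium. The fallback sets out from 2 and 9 and comes back at 11, taking C4 from a formyl group instead of CO. Compound 2 would be lithiated with n-BuLi and quenched with DMF to give 2,4,6-tris(methoxymethoxy)benzaldehyde F1. Rhodium-catalysed 1,2-addition of 9 to F1 (Rh(acac)(CO)2, dppf, aqueous KOH, dioxane, 80 °C) should give racemic 2-[3,4-dimethoxy-5-(3-methylbut-2-en-1-yl)phenyl]-1-[2,4,6-tris(methoxymethoxy)phenyl]prop-2-en-1-ol F2. Oxidation of this doubly activated alcohol with MnO2 in CH2Cl2 would deliver 11.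

2. Step 5. The boryl–copper addition may lose regiocontrol with this moderately electron-rich arylacetylene and give the linear (E)-styrylboronate alongside 9. The 4-methoxy group is twisted out of conjugation by its two neighbours, which should temper this, but the outcome is not certain. The fallback sets out from 6 and comes back at 9, fixing the boron position through a ketone carbon. MeMgBr in THF would give racemic 1-[3,4-dimethoxy-5-(3-methylbut-2-en-1-yl)phenyl]ethanol F3. MnO2 oxidation would give 1-[3,4-dimethoxy-5-(3-methylbut-2-en-1-yl)phenyl]ethanone F4. Enolisation with KN(SiMe3)2 and trapping with PhNTf2 at −78 °C would give 1-[3,4-dimethoxy-5-(3-methylbut-2-en-1-yl)phenyl]ethenyl trifluoromethanesulfonate F5. Miyaura borylation of F5 with 8 (PdCl2(PPh3)2, PPh3, KOPh, toluene, 50 °C) would return 9.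

3. Step 8. Enol silylation may be incomplete, or palladium may transfer slowly to the tetrasubstituted silyl enol ether, so that methanolysis simply returns 13; palladium hydride could also isomerise the prenyl double bond. The fallback sets out from 13 and comes back at 16, using a lithium enolate and a sulfur electrophile instead of palladium. TBSOTf and 2,6-lutidine in CH2Cl2 would give racemic 5,7-bis(tert-butyldimethylsilyloxy)-3-[3,4-dimethoxy-5-(3-methylbut-2-en-1-yl)phenyl]chroman-4-one F6. Deprotonation with LiN(SiMe3)2 in THF at −78 °C and addition of N-tert-butylbenzenesulfinimidoyl chloride should sulfenylate C3 and eliminate in the same pot to 5,7-bis(tert-butyldimethylsilyloxy)-3-[3,4-dimethoxy-5-(3-methylbut-2-en-1-yl)phenyl]-4H-chromen-4-one F7. Bu4NF buffered with AcOH in THF would then release 16.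

**Further compounds**

F1 | step 6 | 2,4,6-tris(methoxymethoxy)benzaldehyde | COCOc1cc(OCOC)c(C=O)c(OCOC)c1
F2 | step 6 | racemic 2-[3,4-dimethoxy-5-(3-methylbut-2-en-1-yl)phenyl]-1-[2,4,6-tris(methoxymethoxy)phenyl]prop-2-en-1-ol | C=C(C(O)c1c(OCOC)cc(OCOC)cc1OCOC)c1cc(OC)c(OC)c(CC=C(C)C)c1
F3 | step 5 | racemic 1-[3,4-dimethoxy-5-(3-methylbut-2-en-1-yl)phenyl]ethanol | COc1cc(C(C)O)cc(CC=C(C)C)c1OC
F4 | step 5 | 1-[3,4-dimethoxy-5-(3-methylbut-2-en-1-yl)phenyl]ethanone | COc1cc(C(C)=O)cc(CC=C(C)C)c1OC
F5 | step 5 | 1-[3,4-dimethoxy-5-(3-methylbut-2-en-1-yl)phenyl]ethenyl trifluoromethanesulfonate | C=C(OS(=O)(=O)C(F)(F)F)c1cc(OC)c(OC)c(CC=C(C)C)c1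
F6 | step 8 | racemic 5,7-bis(tert-butyldimethylsilyloxy)-3-[3,4-dimethoxy-5-(3-methylbut-2-en-1-yl)phenyl]chroman-4-one | COc1cc(C2COc3cc(O[Si](C)(C)C(C)(C)C)cc(O[Si](C)(C)C(C)(C)C)c3C2=O)cc(CC=C(C)C)c1OC
F7 | step 8 | 5,7-bis(tert-butyldimethylsilyloxy)-3-[3,4-dimethoxy-5-(3-methylbut-2-en-1-yl)phenyl]-4H-chromen-4-one | COc1cc(-c2coc3cc(O[Si](C)(C)C(C)(C)C)cc(O[Si](C)(C)C(C)(C)C)c3c2=O)cc(CC=C(C)C)c1OC
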